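Amounts first, in percent of the substrate charged, since a quick number was asked for and the hunch was that the cooler start (80 °C against 100 °C) costs Sunday's flask product.

| setting | dusk | spring | Tuesday's | Sunday's |
|---|---|---|---|---|
| substrate | 0.050 M | 0.050 M | 0.050 M | 0.050 M |
| capture agent | 0.64 mM | 2.3 mM | 3.00 mM | 1.00 mM |
| temperature | 75 °C | 90 °C |  |  |
| remark | run made earlier | run made earlier | at 100 °C throughout | at 80 °C until 2.0 min, from then on at 100 °C |
| time |  |  | 10 min | 10 min |

| run | time / min | product / % | substrate / % |
|---|---|---|---|
| dusk | 1.33 | 1 | 51 |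
| dusk | 3.00 | 3 | 20 |
| dusk | 4.00 | 3 | 13 |
| dusk | 6.00 | 2 | 4 |
| dusk | 8.00 | 7 | 1 |
| spring | 0.333 | 2 | 44 |
| spring | 0.667 | 0 | 18 |
| spring | 1.33 | 1 | 6 |
| spring | 2.50 | 10 | 0 |
| spring | 5.00 | 32 | 0 |

(standard deviation of a reading: 1.5 percentage points)

- steps that have been proposed: intermediate C -> product; substrate -> intermediate B; intermediate C <-> intermediate D; intermediate A -> intermediate D; capture agent + intermediate C -> trapped intermediate; intermediate B -> intermediate C; substrate -> intermediate A

- which of the two ends with the higher amount of product, in percent of the substrate charged ("neither" if they lie within 2 percentage points) (Tuesday's / Sunday's / neither)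
- product at the end, in percent of the substrate charged, Tuesday's
- product at the end, in percent of the substrate charged, Sunday's

Substrate loss gives the clock. The dusk run holds 51% of its substrate at 1.33 min, which reads as a first-order constant of 0.506 min⁻¹; the spring run holds 44% at 0.333 min, which reads as 2.47 min⁻¹. Taking that ratio as exponential in temperature, 100 °C runs 8.25 times as fast as 80 °C. Sunday's flask therefore has 8.24 min of heat-equivalent time, the minutes at 100 °C doing the same substrate loss, against 10 min for Tuesday's flask, a shortfall of 1.76 min.

Product in the spring run climbs 22 percentage points in 2.50 min. With the curve replaced by that mean line, and 100 °C taken as 2.87 times as fast as 90 °C, the line reaches the whole charge at 4.43 min of heat-equivalent time. That is about half of what Sunday's flask has, which leaves room for a curve that bends over, so the shortfall should cost little. The capture agent charged equals 6.00% of the substrate in Tuesday's flask and 2.00% in Sunday's, a gap of 4 points if all of it were consumed one-to-one. The reckoning here commits to neither, less firmly for that gap, and to no level, since product in the spring run is higher at its last reading than at the one before.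

The forecast gives 88% (78% to 93%) for Tuesday's flask and 88% (77% to 95%) for Sunday's, with the words “These are essentially equal”.

The flasks give 60.0% for Tuesday's and 59.6% for Sunday's, so neither, under these steps:

    intermediate C → product (k = 0.0600 min⁻¹, Ea = 117 kJ mol⁻¹)
    substrate → intermediate B (k = 0.840 min⁻¹, Ea = 107 kJ mol⁻¹)
    intermediate C ⇌ intermediate D (K = 23.0, k = 0.0410 min⁻¹, Ea = 109 kJ mol⁻¹, ΔH = −5.00 kJ mol⁻¹)
    intermediate A → intermediate D (k = 0.0850 min⁻¹, Ea = 104 kJ mol⁻¹)
    capture agent + intermediate C → trapped intermediate (k = 3.80 M⁻¹ min⁻¹, Ea = 50.0 kJ mol⁻¹)
    intermediate B → intermediate C (k = 0.230 min⁻¹, Ea = 97.0 kJ mol⁻¹)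
    substrate → intermediate A (k = 0.0640 min⁻¹, Ea = 93.0 kJ mol⁻¹)
    (constants at 80 °C)

Tuesday's flask stands at 55.8% product at 5.00 min and 60.0% at 10.0 min, with 36.7% in intermediate D, the resting state, more than the 0.712% in intermediate C. At that late mean rise of Tuesday's flask, Sunday's shortfall of 1.76 min reckons at 1.5 points; the two flasks, which differ in capture agent as well, stand 0.40 points apart. By the same substrate ratio, the 10 min of the flask like Tuesday's at 115 °C count as 48.7 min at 100 °C, and it ends at 72.2%, above Tuesday's 60.0% at 10 min and below the 80.2% Tuesday's flask reaches at 100 min.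

The readings were computed on assumed constants, noise included.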